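## Retrosynthetic overview

1. Ring B (the 2-methyl-tetrahydropyridine) is closed last: removing both Boc groups from a 26-membered macrodiolide lets the C6' amine condense with a C2' methyl ketone, which is unmasked by ozonolysis of an isopropenyl group.
2. The macrocycle is cut at its two lactone C–O bonds: a macrolactonisation at the allylic alcohol, preceded by the late esterification of two C14 halves (an open-chain acid that carries latent ring B, and the all-cis N-Boc piperidinol, ring A).
3. Ring A is made inside its own half by Cbz hydrogenolysis and intramolecular reductive amination of a δ-amino α-hydroxy methyl ketone, which sets C2 cis to C3 and C6.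
4. Both halves come from (R)-5-(hept-6-enyl)pyrrolidin-2-one (L-pyroglutaminol tosylate plus a hexenyl Grignard reagent), by N-acyl-lactam opening with isopropenylmagnesium bromide, CBS reduction (C3–O) and acrylate cross-metathesis (acid chain).
5. Ring order: piperidine ring A, then the 26-membered ring, then tetrahydropyridine ring B.

Assumption: the SMILES is read as the (2S,3S,6R)-piperidine / (3S,6R)-tetrahydropyridine macrodiolide (each ring numbered N1, C2 = C–CH3, C3 = C–O, C6 = C–chain); metal alkoxide or carboxylate salts that are only protonated on work-up are not numbered separately.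

## Route

**Common intermediate**

Step 1
Reactants: 1 (S)-5-(hydroxymethyl)pyrrolidin-2-one
Product: 2 [(2S)-5-oxopyrrolidin-2-yl]methyl 4-methylbenzenesulfonate
Conditions: TsCl, Et3N, DMAP (cat.), CH2Cl2, 0 °C → rt
Reagents that add atoms: 4-toluenesulfonyl chloride, Cc1ccc(cc1)S(=O)(=O)Cl
Why: Tosylation (sulfonate ester formation) of the primary alcohol activates it for C–C coupling; the lactam N–H does not react and the stereocentre is untouched.

Step 2
Reactants: 2 [(2S)-5-oxopyrrolidin-2-yl]methyl 4-methylbenzenesulfonate; 3 6-bromohex-1-ene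
Product: 5 (5R)-5-(hept-6-en-1-yl)pyrrolidin-2-one, via hex-5-en-1-ylmagnesium bromide 4 (not isolated)
Conditions: 3 (3 equiv), Mg, THF, rt; then Li2CuCl4 (5 mol %), 2, THF, −30 → 0 °C; aq. NH4Cl
Reagents that add atoms: none
Why: Copper-catalysed Grignard–tosylate cross-coupling (Kochi type) displaces the primary tosylate after one equivalent of Grignard reagent has deprotonated the lactam N–H; the stereocentre is not involved and its descriptor changes from S to R only through CIP priorities.

**Half B (acid partner, latent ring B)**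

Step 3
Reactants: 5 (5R)-5-(hept-6-en-1-yl)pyrrolidin-2-one
Product: 6 tert-butyl (2R)-2-(hept-6-en-1-yl)-5-oxopyrrolidine-1-carboxylate
Conditions: Boc2O, Et3N, DMAP (cat.), CH2Cl2, rt
Reagents that add atoms: di-tert-butyl dicarbonate, CC(C)(C)OC(=O)OC(=O)OC(C)(C)C
Why: N-acylation (Boc protection) turns the lactam into an imide-like carbonyl that a Grignard reagent can open, and installs the N-protecting group that survives to the last step.

Step 4
Reactants: 6 tert-butyl (2R)-2-(hept-6-en-1-yl)-5-oxopyrrolidine-1-carboxylate; 7 methyl acrylate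
Product: 8 tert-butyl (2R)-2-[(6E)-8-methoxy-8-oxooct-6-en-1-yl]-5-oxopyrrolidine-1-carboxylate
Conditions: 7 (5 equiv), second-generation Hoveyda–Grubbs catalyst (3 mol %), CH2Cl2, 40 °C
Reagents that add atoms: none
Why: Olefin cross-metathesis between a terminal alkene and an electron-poor acrylate is selective for the (E)-cross product and completes the carbon count of the acid chain.

Step 5
Reactants: 8 tert-butyl (2R)-2-[(6E)-8-methoxy-8-oxooct-6-en-1-yl]-5-oxopyrrolidine-1-carboxylate
Product: 9 tert-butyl (2R)-2-(8-methoxy-8-oxooctyl)-5-oxopyrrolidine-1-carboxylate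
Conditions: H2 (1 atm), Pd/C (10 wt %), EtOAc, rt
Reagents that add atoms: none
Why: Heterogeneous catalytic hydrogenation saturates the enoate before any other alkene is present.

Step 6
Reactants: 9 tert-butyl (2R)-2-(8-methoxy-8-oxooctyl)-5-oxopyrrolidine-1-carboxylate; 10 isopropenylmagnesium bromide
Product: 11 methyl (9R)-9-[(tert-butoxycarbonyl)amino]-13-methyl-12-oxotetradec-13-enoate
Conditions: 10 (1.2 equiv), THF, −78 °C; aq. NH4Cl at −78 °C
Reagents that add atoms: none
Why: Grignard ring-opening of an N-Boc lactam (nucleophilic acyl substitution) is faster at −78 °C than addition to the remote methyl ester, and the stable tetrahedral adduct prevents double addition.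

Step 7
Reactants: 11 methyl (9R)-9-[(tert-butoxycarbonyl)amino]-13-methyl-12-oxotetradec-13-enoate
Product: 12 methyl (9R,12S)-9-[(tert-butoxycarbonyl)amino]-12-hydroxy-13-methyltetradec-13-enoate
Conditions: (R)-2-methyl-CBS-oxazaborolidine (20 mol %), catecholborane (1.8 equiv), toluene, −78 °C; MeOH, then aq. NaHCO3
Reagents that add atoms: none
Why: Corey–Bakshi–Shibata reduction with the (R)-catalyst treats the branched isopropenyl group as the large substituent and delivers hydride to give the (12S)-allylic alcohol by reagent control.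

Step 8
Reactants: 12 methyl (9R,12S)-9-[(tert-butoxycarbonyl)amino]-12-hydroxy-13-methyltetradec-13-enoate
Product: 13 methyl (9R,12S)-9-[(tert-butoxycarbonyl)amino]-12-[(tert-butyldimethylsilyl)oxy]-13-methyltetradec-13-enoate
Conditions: TBSCl, imidazole, DMF, rt
Reagents that add atoms: tert-butyldimethylsilyl chloride, CC(C)(C)[Si](C)(C)Cl
Why: Silyl ether formation blocks the allylic hydroxyl so that only the piperidinol can be acylated in the fragment coupling.

Step 9
Reactants: 13 methyl (9R,12S)-9-[(tert-butoxycarbonyl)amino]-12-[(tert-butyldimethylsilyl)oxy]-13-methyltetradec-13-enoate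
Product: 14 (9R,12S)-9-[(tert-butoxycarbonyl)amino]-12-[(tert-butyldimethylsilyl)oxy]-13-methyltetradec-13-enoic acid
Conditions: LiOH·H2O, THF/MeOH/H2O, rt; then 1 M HCl to pH 4
Reagents that add atoms: lithium hydroxide, [Li+].[OH-]
Why: Saponification of the unhindered methyl ester leaves the Boc carbamate and the TBS ether intact.

**Half A (alcohol partner, ring A)**

Step 10
Reactants: 5 (5R)-5-(hept-6-en-1-yl)pyrrolidin-2-one
Product: 15 benzyl (2R)-2-(hept-6-en-1-yl)-5-oxopyrrolidine-1-carboxylate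
Conditions: LiN(SiMe3)2, THF, −78 °C; CbzCl, −78 → 0 °C
Reagents that add atoms: benzyl chloroformate, O=C(Cl)OCc1ccccc1
Why: N-acylation of the lithiated lactam gives the Cbz imide, which activates the ring for opening and is later removed by the same hydrogenation that closes ring A.

Step 11
Reactants: 15 benzyl (2R)-2-(hept-6-en-1-yl)-5-oxopyrrolidine-1-carboxylate; 10 isopropenylmagnesium bromide
Product: 16 benzyl [(6R)-2-methyl-3-oxotrideca-1,12-dien-6-yl]carbamate
Conditions: 10 (1.2 equiv), THF, −78 °C; aq. NH4Cl at −78 °C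
Reagents that add atoms: none
Why: Grignard ring-opening of the N-Cbz lactam (nucleophilic acyl substitution) gives the open-chain isopropenyl ketone, with no competing ester in the molecule.

Step 12
Reactants: 16 benzyl [(6R)-2-methyl-3-oxotrideca-1,12-dien-6-yl]carbamate
Product: 17 benzyl [(3S,6R)-3-hydroxy-2-methyltrideca-1,12-dien-6-yl]carbamate
Conditions: (R)-2-methyl-CBS-oxazaborolidine (20 mol %), catecholborane (1.8 equiv), toluene, −78 °C; MeOH, then aq. NaHCO3
Reagents that add atoms: none
Why: CBS reduction with the (R)-catalyst sets the (3S)-carbinol as in step 7, and catecholborane does not hydroborate the terminal alkene at −78 °C.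

Step 13
Reactants: 18 acryloyl chloride; 19 2-(trimethylsilyl)ethanol
Product: 20 2-(trimethylsilyl)ethyl acrylate
Conditions: Et3N, CH2Cl2, 0 °C (trace BHT)
Reagents that add atoms: none
Why: Acid chloride esterification gives the acrylate of a fluoride-labile ester group that is orthogonal to Boc, to hydrogenation and to the later ester linkage.

Step 14
Reactants: 17 benzyl [(3S,6R)-3-hydroxy-2-methyltrideca-1,12-dien-6-yl]carbamate; 20 2-(trimethylsilyl)ethyl acrylate
Product: 21 2-(trimethylsilyl)ethyl (2E,9R,12S)-9-{[(benzyloxy)carbonyl]amino}-12-hydroxy-13-methyltetradeca-2,13-dienoate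
Conditions: 20 (3 equiv), second-generation Hoveyda–Grubbs catalyst (5 mol %), CH2Cl2, 40 °C
Reagents that add atoms: none
Why: Cross-metathesis occurs only at the monosubstituted terminal alkene because the 1,1-disubstituted allylic-alcohol alkene is too hindered to enter the catalytic cycle.

Step 15
Reactants: 21 2-(trimethylsilyl)ethyl (2E,9R,12S)-9-{[(benzyloxy)carbonyl]amino}-12-hydroxy-13-methyltetradeca-2,13-dienoate
Product: 23 2-(trimethylsilyl)ethyl (2E,9R,12S)-9-{[(benzyloxy)carbonyl]amino}-12-hydroxy-13-oxotetradec-2-enoate, via isopropenyl ozonide 22 (not isolated)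
Conditions: O3 (about 1 equiv, Sudan Red 7B end point), CH2Cl2, −78 °C; then PPh3, −78 °C → rt
Reagents that add atoms: ozone, [O-][O+]=O
Why: Chemoselective ozonolysis cleaves the electron-rich 1,1-disubstituted alkene far faster than the electron-poor enoate and unmasks the methyl ketone without touching the carbinol stereocentre.

Step 16
Reactants: 23 2-(trimethylsilyl)ethyl (2E,9R,12S)-9-{[(benzyloxy)carbonyl]amino}-12-hydroxy-13-oxotetradec-2-enoate
Product: 26 2-(trimethylsilyl)ethyl 8-[(2R,5S,6S)-5-hydroxy-6-methylpiperidin-2-yl]octanoate, via amino ketone 24 (not isolated), via cyclic imine 25 (not isolated)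
Conditions: H2 (1–3 atm), Pd/C (10 wt %), EtOAc/EtOH (1:1), rt
Reagents that add atoms: none
Why: In this hydrogenation cascade (enoate saturation, Cbz hydrogenolysis, intramolecular reductive amination) the cyclic imine takes up hydrogen on the face opposite the cis C3–OH and C6 chain, which sets C2 as S and gives the all-cis piperidine.

Step 17
Reactants: 26 2-(trimethylsilyl)ethyl 8-[(2R,5S,6S)-5-hydroxy-6-methylpiperidin-2-yl]octanoate
Product: 27 tert-butyl (2S,3S,6R)-3-hydroxy-2-methyl-6-{8-oxo-8-[2-(trimethylsilyl)ethoxy]octyl}piperidine-1-carboxylate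
Conditions: Boc2O (3 equiv), Et3N, 1,4-dioxane, 50 °C
Reagents that add atoms: di-tert-butyl dicarbonate, CC(C)(C)OC(=O)OC(=O)OC(C)(C)C
Why: Carbamate formation on the more nucleophilic nitrogen (no DMAP, so the hydroxyl stays free) prevents N-acylation in the two ester-forming steps.

**Fragment coupling and endgame**

Step 18
Reactants: 14 (9R,12S)-9-[(tert-butoxycarbonyl)amino]-12-[(tert-butyldimethylsilyl)oxy]-13-methyltetradec-13-enoic acid; 27 tert-butyl (2S,3S,6R)-3-hydroxy-2-methyl-6-{8-oxo-8-[2-(trimethylsilyl)ethoxy]octyl}piperidine-1-carboxylate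
Product: 29 piperidin-3-yl ester of 14 with 27 (TMSE ester and TBS ether intact), via mixed anhydride 28 (not isolated)
Conditions: 14, 2,4,6-trichlorobenzoyl chloride, Et3N, THF, rt; then 27, DMAP, toluene, rt → 40 °C
Reagents that add atoms: none
Why: Yamaguchi esterification joins the two C14 halves at the only free hydroxyl (piperidine C3–OH) and the only free carboxyl, with no change at any stereocentre.

Step 19
Reactants: 29 piperidin-3-yl ester of 14 with 27
Product: 30 seco acid (free chain carboxyl on ring A, free allylic hydroxyl on half B)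
Conditions: TBAF (5 equiv), THF, 0 °C → rt; then AcOH
Reagents that add atoms: none
Why: Fluoride-induced desilylation fragments the 2-(trimethylsilyl)ethyl ester and cleaves the TBS ether in one operation, while the Boc groups and the inter-fragment ester are inert.

Step 20
Reactants: 30 seco acid
Product: 32 bis-Boc isopropenyl macrodiolide (26-membered ring), via mixed anhydride 31 (not isolated)
Conditions: 2,4,6-trichlorobenzoyl chloride, Et3N, THF, rt; then slow addition to DMAP, toluene, 80 °C (final 1 mM)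
Reagents that add atoms: none
Why: Yamaguchi macrolactonisation under high dilution closes the large, unstrained 26-membered ring by O-acylation of the allylic alcohol with retention at C3'.

Step 21
Reactants: 32 bis-Boc isopropenyl macrodiolide
Product: 34 bis-Boc methyl ketone macrodiolide, via macrocycle ozonide 33 (not isolated)
Conditions: O3, CH2Cl2, −78 °C; then PPh3, −78 °C → rt
Reagents that add atoms: ozone, [O-][O+]=O
Why: Ozonolysis of the only alkene gives the α-acyloxy methyl ketone under neutral conditions that do not epimerise C3' or affect carbamates and lactones.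

Step 22
Reactants: 34 bis-Boc methyl ketone macrodiolide
Product: 36 target CNP0304114.1, via diamino ketone 35 (not isolated)
Conditions: TFA/CH2Cl2 (1:4), 0 °C; concentrate; aq. NaHCO3/CH2Cl2, rt
Reagents that add atoms: none
Why: Acidolytic removal of both Boc groups followed by neutralisation lets the primary δ-amine condense with the methyl ketone to the six-membered cyclic ketimine (intramolecular imine formation), while the hindered piperidine N–H stays free as in the target.

## Compound list

1 | (S)-5-(hydroxymethyl)pyrrolidin-2-one (L-pyroglutaminol) | O=C1CC[C@@H](CO)N1 | starting material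
2 | [(2S)-5-oxopyrrolidin-2-yl]methyl 4-methylbenzenesulfonate | O=C1CC[C@@H](COS(=O)(=O)c2ccc(C)cc2)N1 | intermediate
3 | 6-bromohex-1-ene | C=CCCCCBr | starting material
4 | hex-5-en-1-ylmagnesium bromide | C=CCCCC[Mg]Br | intermediate (not isolated)
5 | (5R)-5-(hept-6-en-1-yl)pyrrolidin-2-one | O=C1CC[C@@H](CCCCCC=C)N1 | intermediate
6 | tert-butyl (2R)-2-(hept-6-en-1-yl)-5-oxopyrrolidine-1-carboxylate | O=C1CC[C@@H](CCCCCC=C)N1C(=O)OC(C)(C)C | intermediate
7 | methyl acrylate | C=CC(=O)OC | starting material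
8 | tert-butyl (2R)-2-[(6E)-8-methoxy-8-oxooct-6-en-1-yl]-5-oxopyrrolidine-1-carboxylate | O=C1CC[C@@H](CCCCC/C=C/C(=O)OC)N1C(=O)OC(C)(C)C | intermediate
9 | tert-butyl (2R)-2-(8-methoxy-8-oxooctyl)-5-oxopyrrolidine-1-carboxylate | O=C1CC[C@@H](CCCCCCCC(=O)OC)N1C(=O)OC(C)(C)C | intermediate
10 | isopropenylmagnesium bromide (prop-1-en-2-ylmagnesium bromide) | CC(=C)[Mg]Br | starting material
11 | methyl (9R)-9-[(tert-butoxycarbonyl)amino]-13-methyl-12-oxotetradec-13-enoate | COC(=O)CCCCCCC[C@@H](NC(=O)OC(C)(C)C)CCC(=O)C(C)=C | intermediate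
12 | methyl (9R,12S)-9-[(tert-butoxycarbonyl)amino]-12-hydroxy-13-methyltetradec-13-enoate | COC(=O)CCCCCCC[C@@H](NC(=O)OC(C)(C)C)CC[C@H](O)C(C)=C | intermediate
13 | methyl (9R,12S)-9-[(tert-butoxycarbonyl)amino]-12-[(tert-butyldimethylsilyl)oxy]-13-methyltetradec-13-enoate | COC(=O)CCCCCCC[C@@H](NC(=O)OC(C)(C)C)CC[C@H](O[Si](C)(C)C(C)(C)C)C(C)=C | intermediate
14 | (9R,12S)-9-[(tert-butoxycarbonyl)amino]-12-[(tert-butyldimethylsilyl)oxy]-13-methyltetradec-13-enoic acid | OC(=O)CCCCCCC[C@@H](NC(=O)OC(C)(C)C)CC[C@H](O[Si](C)(C)C(C)(C)C)C(C)=C | intermediate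
15 | benzyl (2R)-2-(hept-6-en-1-yl)-5-oxopyrrolidine-1-carboxylate | O=C1CC[C@@H](CCCCCC=C)N1C(=O)OCc2ccccc2 | intermediate
16 | benzyl [(6R)-2-methyl-3-oxotrideca-1,12-dien-6-yl]carbamate | C=CCCCCC[C@@H](NC(=O)OCc1ccccc1)CCC(=O)C(C)=C | intermediate
17 | benzyl [(3S,6R)-3-hydroxy-2-methyltrideca-1,12-dien-6-yl]carbamate | C=CCCCCC[C@@H](NC(=O)OCc1ccccc1)CC[C@H](O)C(C)=C | intermediate
18 | acryloyl chloride | C=CC(=O)Cl | starting material
19 | 2-(trimethylsilyl)ethanol | C[Si](C)(C)CCO | starting material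
20 | 2-(trimethylsilyl)ethyl acrylate | C=CC(=O)OCC[Si](C)(C)C | intermediate
21 | 2-(trimethylsilyl)ethyl (2E,9R,12S)-9-{[(benzyloxy)carbonyl]amino}-12-hydroxy-13-methyltetradeca-2,13-dienoate | C[Si](C)(C)CCOC(=O)/C=C/CCCCC[C@@H](NC(=O)OCc1ccccc1)CC[C@H](O)C(C)=C | intermediate
22 | isopropenyl ozonide of 21 (3-methyl-1,2,4-trioxolan-3-yl in place of isopropenyl) | C[Si](C)(C)CCOC(=O)/C=C/CCCCC[C@@H](NC(=O)OCc1ccccc1)CC[C@H](O)C2(C)OOCO2 | intermediate (not isolated)
23 | 2-(trimethylsilyl)ethyl (2E,9R,12S)-9-{[(benzyloxy)carbonyl]amino}-12-hydroxy-13-oxotetradec-2-enoate | C[Si](C)(C)CCOC(=O)/C=C/CCCCC[C@@H](NC(=O)OCc1ccccc1)CC[C@H](O)C(C)=O | intermediate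
24 | 2-(trimethylsilyl)ethyl (9R,12S)-9-amino-12-hydroxy-13-oxotetradecanoate | C[Si](C)(C)CCOC(=O)CCCCCCC[C@@H](N)CC[C@H](O)C(C)=O | intermediate (not isolated)
25 | 2-(trimethylsilyl)ethyl 8-[(2R,5S)-5-hydroxy-6-methyl-2,3,4,5-tetrahydropyridin-2-yl]octanoate | CC1=N[C@H](CCCCCCCC(=O)OCC[Si](C)(C)C)CC[C@@H]1O | intermediate (not isolated)
26 | 2-(trimethylsilyl)ethyl 8-[(2R,5S,6S)-5-hydroxy-6-methylpiperidin-2-yl]octanoate | C[C@@H]1N[C@H](CCCCCCCC(=O)OCC[Si](C)(C)C)CC[C@@H]1O | intermediate
27 | tert-butyl (2S,3S,6R)-3-hydroxy-2-methyl-6-{8-oxo-8-[2-(trimethylsilyl)ethoxy]octyl}piperidine-1-carboxylate | C[C@@H]1N(C(=O)OC(C)(C)C)[C@H](CCCCCCCC(=O)OCC[Si](C)(C)C)CC[C@@H]1O | intermediate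
28 | mixed anhydride of 14 with 2,4,6-trichlorobenzoic acid | O=C(OC(=O)CCCCCCC[C@@H](NC(=O)OC(C)(C)C)CC[C@H](O[Si](C)(C)C(C)(C)C)C(C)=C)c1c(Cl)cc(Cl)cc1Cl | intermediate (not isolated)
29 | tert-butyl (2S,3S,6R)-3-{[(9R,12S)-9-[(tert-butoxycarbonyl)amino]-12-[(tert-butyldimethylsilyl)oxy]-13-methyltetradec-13-enoyl]oxy}-2-methyl-6-{8-oxo-8-[2-(trimethylsilyl)ethoxy]octyl}piperidine-1-carboxylate | C[C@@H]1N(C(=O)OC(C)(C)C)[C@H](CCCCCCCC(=O)OCC[Si](C)(C)C)CC[C@@H]1OC(=O)CCCCCCC[C@@H](NC(=O)OC(C)(C)C)CC[C@H](O[Si](C)(C)C(C)(C)C)C(C)=C | intermediate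
30 | 8-[(2R,5S,6S)-1-(tert-butoxycarbonyl)-5-{[(9R,12S)-9-[(tert-butoxycarbonyl)amino]-12-hydroxy-13-methyltetradec-13-enoyl]oxy}-6-methylpiperidin-2-yl]octanoic acid (seco acid) | C[C@@H]1N(C(=O)OC(C)(C)C)[C@H](CCCCCCCC(=O)O)CC[C@@H]1OC(=O)CCCCCCC[C@@H](NC(=O)OC(C)(C)C)CC[C@H](O)C(C)=C | intermediate
31 | mixed anhydride of seco acid 30 with 2,4,6-trichlorobenzoic acid | C[C@@H]1N(C(=O)OC(C)(C)C)[C@H](CCCCCCCC(=O)OC(=O)c2c(Cl)cc(Cl)cc2Cl)CC[C@@H]1OC(=O)CCCCCCC[C@@H](NC(=O)OC(C)(C)C)CC[C@H](O)C(C)=C | intermediate (not isolated)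
32 | bis-Boc isopropenyl macrodiolide: 26-membered dilactone formed by closing the carboxyl of 30 onto its (12S)-allylic hydroxyl; holds the N-Boc (2S,3S,6R)-piperidine, an (R)-CH–NHBoc and an (S)-CH(O-acyl)–C(CH3)=CH2 unit | C[C@@H]1N(C(=O)OC(C)(C)C)[C@@H]2CCCCCCCC(=O)O[C@H](C(C)=C)CC[C@H](NC(=O)OC(C)(C)C)CCCCCCCC(=O)O[C@H]1CC2 | intermediate
33 | macrocycle ozonide of 32 (3-methyl-1,2,4-trioxolan-3-yl in place of isopropenyl) | C[C@@H]1N(C(=O)OC(C)(C)C)[C@@H]2CCCCCCCC(=O)O[C@H](C3(C)OOCO3)CC[C@H](NC(=O)OC(C)(C)C)CCCCCCCC(=O)O[C@H]1CC2 | intermediate (not isolated)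
34 | bis-Boc methyl ketone macrodiolide (32 with acetyl in place of isopropenyl) | C[C@@H]1N(C(=O)OC(C)(C)C)[C@@H]2CCCCCCCC(=O)O[C@H](C(C)=O)CC[C@H](NC(=O)OC(C)(C)C)CCCCCCCC(=O)O[C@H]1CC2 | intermediate
35 | diamino ketone macrodiolide (34 without both Boc groups) | C[C@@H]1N[C@@H]2CCCCCCCC(=O)O[C@H](C(C)=O)CC[C@H](N)CCCCCCCC(=O)O[C@H]1CC2 | intermediate (not isolated)
36 | CNP0304114.1: 26-membered dilactone of the (2S,3S,6R)-piperidine hydroxy acid and the (3S,6R)-2-methyl-tetrahydropyridine hydroxy acid | CC1=N[C@@H]2CCCCCCCC(=O)O[C@H]3CC[C@@H](CCCCCCCC(=O)O[C@H]1CC2)N[C@H]3C | target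

## Step count and risks

Total step count: 22. Longest linear sequence: 14 steps (1, 2, 3–9, 18–22; the sequence 1, 2, 10–12, 14–17, 18–22 is equally long).

**Step 15 (selective ozonolysis).** The enoate or the benzyl group may be attacked, or the free α-hydroxy ketone may degrade. The fallback sets out from 17 and comes back to the route at 23. Both alkenes of 17 are ozonised to completion (O3, CH2Cl2, −78 °C; PPh3) to give the keto aldehyde benzyl [(3S,6R)-3-hydroxy-2,12-dioxododecan-6-yl]carbamate F1. The aldehyde alone is then olefinated with the stabilised ylide Ph3P=CHCO2CH2CH2SiMe3 (CH2Cl2, rt), which does not react with the ketone. This gives 23 without metathesis and without any need to distinguish two alkenes.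

**Step 20 (macrolactonisation).** Oligomerisation or sluggish acylation of the branched allylic alcohol may lower the yield. The fallback sets out from 27 and 12 and comes back at 32; it reverses the order of the two ester bonds so that the ring is closed at the piperidine C3–OH instead.
- 27 is silylated (TBSOTf, 2,6-lutidine) to tert-butyl (2S,3S,6R)-3-[(tert-butyldimethylsilyl)oxy]-2-methyl-6-{8-oxo-8-[2-(trimethylsilyl)ethoxy]octyl}piperidine-1-carboxylate F2.
- The silylethyl ester alone is cleaved with a slight excess of TBAF at 0 °C to give 8-[(2R,5S,6S)-1-(tert-butoxycarbonyl)-5-[(tert-butyldimethylsilyl)oxy]-6-methylpiperidin-2-yl]octanoic acid F3.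
- Yamaguchi esterification of F3 with the allylic alcohol 12 gives the allylic ester of 12 with F3 F4.
- Me3SnOH (1,2-dichloroethane, 80 °C) cleaves only the methyl ester to give the carboxylic acid from F4 F5.
- HF·pyridine removes the silyl ether to give the hydroxy acid from F5 F6.
- Yamaguchi lactonisation of F6 onto the piperidine hydroxyl delivers 32.

**Step 22 (Boc removal and imine closure).** The α-acyloxy ketone may epimerise or undergo acyl transfer during the acid treatment and neutralisation. The fallback sets out from 32 and comes back at 35, which closes to 36 as before; it removes the carbamates before the ketone exists. 32 is treated with TFA/CH2Cl2 to give the bis-amine isopropenyl macrodiolide F7 as its bis(trifluoroacetate). This doubly protonated salt, whose ammonium groups are inert to ozone, is ozonised in CH2Cl2/MeOH at −78 °C and reduced with Me2S to give the salt of 35. Buffering with NaOAc/NaHCO3 then closes the imine.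

## Further compounds

F1 | step 15 | benzyl [(3S,6R)-3-hydroxy-2,12-dioxododecan-6-yl]carbamate | O=CCCCCC[C@@H](NC(=O)OCc1ccccc1)CC[C@H](O)C(C)=O
F2 | step 20 | tert-butyl (2S,3S,6R)-3-[(tert-butyldimethylsilyl)oxy]-2-methyl-6-{8-oxo-8-[2-(trimethylsilyl)ethoxy]octyl}piperidine-1-carboxylate | C[C@@H]1N(C(=O)OC(C)(C)C)[C@H](CCCCCCCC(=O)OCC[Si](C)(C)C)CC[C@@H]1O[Si](C)(C)C(C)(C)C
F3 | step 20 | 8-[(2R,5S,6S)-1-(tert-butoxycarbonyl)-5-[(tert-butyldimethylsilyl)oxy]-6-methylpiperidin-2-yl]octanoic acid | C[C@@H]1N(C(=O)OC(C)(C)C)[C@H](CCCCCCCC(=O)O)CC[C@@H]1O[Si](C)(C)C(C)(C)C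
F4 | step 20 | allylic ester of 12 with F3 (methyl ester and TBS ether intact) | C[C@@H]1N(C(=O)OC(C)(C)C)[C@H](CCCCCCCC(=O)O[C@H](C(C)=C)CC[C@H](NC(=O)OC(C)(C)C)CCCCCCCC(=O)OC)CC[C@@H]1O[Si](C)(C)C(C)(C)C
F5 | step 20 | carboxylic acid from F4 (methyl ester cleaved) | C[C@@H]1N(C(=O)OC(C)(C)C)[C@H](CCCCCCCC(=O)O[C@H](C(C)=C)CC[C@H](NC(=O)OC(C)(C)C)CCCCCCCC(=O)O)CC[C@@H]1O[Si](C)(C)C(C)(C)C
F6 | step 20 | hydroxy acid from F5 (TBS ether removed) | C[C@@H]1N(C(=O)OC(C)(C)C)[C@H](CCCCCCCC(=O)O[C@H](C(C)=C)CC[C@H](NC(=O)OC(C)(C)C)CCCCCCCC(=O)O)CC[C@@H]1O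
F7 | step 22 | bis-amine isopropenyl macrodiolide (32 without its two Boc groups) | C[C@@H]1N[C@@H]2CCCCCCCC(=O)O[C@H](C(C)=C)CC[C@H](N)CCCCCCCC(=O)O[C@H]1CC2
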